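**Plan**

- Retrosynthesis: the C1 methyl imine is taken back to a lactam (C1=O). N2–C3 and C4–C4a are then cut together, giving propene and an N-pivaloyloxy benzamide. The C5–C1' biaryl bond is cut next, and the oxygenated naphthalene ring last, to an anisyl carbene complex, CO and propyne.
- Enabling feature: C3–C4 with the C3 methyl group is a propene unit spanning N2 and the ring A carbon C4a. C4a is ortho to C8a, whose carbon C1 can be carried as an amide carbonyl that directs rhodium to C4a–H; the C8 methoxy group blocks the other ortho position.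
- Forward order: naphthalene ring by Dötz benzannulation, biaryl by Suzuki–Miyaura coupling, nitrogen ring by rhodium-catalysed C–H annulation with propene, then exchange of the C1 carbonyl for the methyl imine through the N-Boc lactam.
- Stereochemistry: C3 (S) is set in the annulation by the chiral cyclopentadienyl ligand on rhodium and is not touched afterwards.

Key step: step 9

Assumption: the target structure fixes only C3 (S). The hindered C5–C1' axis is left as it forms, so both rotamers about it are expected from step 9 onward; they are diastereomers and can be separated by chromatography at lactam 17 or at the end if one is wanted.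

Remark: Cpx is the cyclopentadienyl ligand C29H23O2 in which two adjacent ring carbons are bridged by the two CH2 groups of a 3,3'-dimethoxy-1,1'-binaphthalene-2,2'-diyl-bis(methylene) unit. The precatalyst (Cpx)Rh(C2H4)2 is therefore C33H31O2Rh. Both antipodes are available from the two enantiomers of BINOL.

**Step 1**
Reactants: 1 2-bromoanisole
Product: 4 pentacarbonyl[methoxy(2-methoxyphenyl)methylidene]chromium, via 2-methoxyphenyllithium 2 (not isolated), via lithium acylchromate 3 (not isolated)
Conditions: n-BuLi, THF, −78 °C; Cr(CO)6, −78 °C to rt; then Me3OBF4, CH2Cl2, 0 °C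
Reagents that add atoms: chromium hexacarbonyl O=C=[Cr](=C=O)(=C=O)(=C=O)(=C=O)=C=O; trimethyloxonium tetrafluoroborate C[O+](C)C.F[B-](F)(F)F (n-BuLi, [Li]CCCC, supplies the lithium of 2 and 3 only)
Why: Fischer carbene synthesis: bromine–lithium exchange gives the aryllithium, which adds to a CO ligand of Cr(CO)6, and the resulting acylchromate is O-methylated by Meerwein's salt.

**Step 2**
Reactants: 4 pentacarbonyl[methoxy(2-methoxyphenyl)methylidene]chromium; 5 propyne
Product: 7 4,5-dimethoxy-2-methylnaphthalen-1-ol, via tricarbonylchromium naphthol complex 6 (not isolated)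
Conditions: propyne (4 equiv), THF, 50 °C, sealed tube; then air, Et2O, rt
Reagents that add atoms: none
Why: Dötz benzannulation: the unsubstituted alkyne carbon bonds to the carbene carbon, CO inserts next to the methyl-bearing carbon, and 6π closure onto the free ortho carbon of the anisyl ring places the methyl group beside the new phenol carbon and the two methoxy groups peri to each other; air then strips the Cr(CO)3 unit from complex 6, and 7 should be used at once.

**Step 3**
Reactants: 7 4,5-dimethoxy-2-methylnaphthalen-1-ol
Product: 8 4,5-dimethoxy-2-methylnaphthalen-1-yl trifluoromethanesulfonate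
Conditions: Tf2O, pyridine, CH2Cl2, −78 to 0 °C
Reagents that add atoms: triflic anhydride O=S(=O)(OS(=O)(=O)C(F)(F)F)C(F)(F)F
Why: O-sulfonylation of a phenol, which turns the oxidation-prone naphthol into a stable cross-coupling electrophile at C1'.

**Step 4**
Reactants: 9 methyl 2,4-dimethoxybenzoate
Product: 10 methyl 5-bromo-2,4-dimethoxybenzoate
Conditions: NBS, MeCN, rt
Reagents that add atoms: N-bromosuccinimide O=C1CCC(=O)N1Br
Why: Electrophilic aromatic bromination: C5 is para to the C2 methoxy group and ortho to the C4 methoxy group, whereas C3 lies shielded between two methoxy groups and C6 is deactivated by the ester.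

**Step 5**
Reactants: 10 methyl 5-bromo-2,4-dimethoxybenzoate
Product: 11 methyl 2,4-dimethoxy-5-(4,4,5,5-tetramethyl-1,3,2-dioxaborolan-2-yl)benzoate
Conditions: B2pin2, PdCl2(dppf) (3 mol%), KOAc, 1,4-dioxane, 90 °C
Reagents that add atoms: bis(pinacolato)diboron CC1(C)OB(OC1(C)C)B1OC(C)(C)C(C)(C)O1
Why: Miyaura borylation: zerovalent palladium inserts into the C–Br bond and acetate-assisted transmetalation with B2pin2 gives the aryl pinacol boronate, the ester being inert to KOAc.

**Step 6**
Reactants: 8 4,5-dimethoxy-2-methylnaphthalen-1-yl trifluoromethanesulfonate; 11 methyl 2,4-dimethoxy-5-(4,4,5,5-tetramethyl-1,3,2-dioxaborolan-2-yl)benzoate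
Product: 12 methyl 5-(4,5-dimethoxy-2-methylnaphthalen-1-yl)-2,4-dimethoxybenzoate
Conditions: Pd(OAc)2 (4 mol%), SPhos (8 mol%), K3PO4, toluene/H2O 10:1, 100 °C
Reagents that add atoms: none
Why: Suzuki–Miyaura coupling: the bulky, electron-rich biaryl phosphine is a standard choice for tri-ortho-substituted biaryls and hindered aryl triflates, and carrying boron on the benzoate keeps the hindered, electron-rich naphthalene off the protodeboronation-prone side.

**Step 7**
Reactants: 12 methyl 5-(4,5-dimethoxy-2-methylnaphthalen-1-yl)-2,4-dimethoxybenzoate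
Product: 13 5-(4,5-dimethoxy-2-methylnaphthalen-1-yl)-2,4-dimethoxybenzoic acid
Conditions: LiOH, THF/MeOH/H2O, 50 °C; then 1 M HCl
Reagents that add atoms: lithium hydroxide [Li+].[OH-]
Why: Ester saponification; no other base-labile group is present.

**Step 8**
Reactants: 13 5-(4,5-dimethoxy-2-methylnaphthalen-1-yl)-2,4-dimethoxybenzoic acid
Product: 15 5-(4,5-dimethoxy-2-methylnaphthalen-1-yl)-2,4-dimethoxy-N-(pivaloyloxy)benzamide, via acid chloride 14 (not isolated)
Conditions: (COCl)2, DMF (cat.), CH2Cl2, 0 °C to rt; then PivONH2·TfOH, K2CO3, EtOAc/H2O, 0 °C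
Reagents that add atoms: O-pivaloylhydroxylammonium triflate CC(C)(C)C(=O)ON.OS(=O)(=O)C(F)(F)F (oxalyl chloride, O=C(Cl)C(=O)Cl, supplies the chlorine of 14 only)
Why: Acid chloride formation followed by Schotten–Baumann N-acylation of O-pivaloylhydroxylamine is the standard entry to N-acyloxy amides, and the cold biphasic carbonate medium avoids Lossen rearrangement.

**Step 9**
Reactants: 15 5-(4,5-dimethoxy-2-methylnaphthalen-1-yl)-2,4-dimethoxy-N-(pivaloyloxy)benzamide; 16 propene
Product: 17 (3S)-5-(4,5-dimethoxy-2-methylnaphthalen-1-yl)-6,8-dimethoxy-3-methyl-3,4-dihydroisoquinolin-1(2H)-one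
Conditions: (Cpx)Rh(C2H4)2 (5 mol%), (BzO)2 (5 mol%), EtOH, rt, N2 purge; then 15, propene (2 bar), 23 to 40 °C
Reagents that add atoms: none
Why: Dibenzoyl peroxide oxidises the monovalent rhodium precatalyst to the trivalent carboxylate (Cpx)Rh(O2CPh)2 (the purge removes the liberated ethylene), which metalates the only free ortho C–H of 15 (the future C4a) by carboxylate-assisted concerted metalation–deprotonation to a five-membered N,C-rhodacycle; propene then inserts into the Rh–aryl bond, and C–N bond formation with the N–O bond as internal oxidant releases 17, pivalic acid and trivalent rhodium. The closest known reaction type is the enantioselective annulation of O-acyl benzhydroxamates with terminal alkenes under chiral cyclopentadienyl rhodium catalysis, which gives 3-substituted dihydroisoquinolones. The nitrogen ring closes as a formal [4+2] annulation in which C4–C4a is made by migratory insertion and N2–C3 by C(sp3)–N reductive elimination from a seven-membered rhodacycle. C3 is set at insertion: the binaphthyl wall of the ligand should admit propene with one face only, and the ligand antipode is chosen so that rhodium, and then nitrogen, end on the Si face of the methyl-bearing carbon, which corresponds to 3S. The step needs site selectivity (secured by the C8 methoxy group, which blocks the second ortho position), the 3-methyl rather than 4-methyl sense of insertion (the aryl group should migrate to the CH2 carbon because this sparsely substituted ligand leaves room at rhodium for the methyl-bearing carbon) and enantiofacial control (ligand). The orthogonal naphthyl ring beside the reacting C–H bond should slow metalation, which is why mild warming is allowed for, and both rotamers about the new tetra-ortho-substituted axis are expected.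

**Step 10**
Reactants: 17 (3S)-5-(4,5-dimethoxy-2-methylnaphthalen-1-yl)-6,8-dimethoxy-3-methyl-3,4-dihydroisoquinolin-1(2H)-one
Product: 18 tert-butyl (3S)-5-(4,5-dimethoxy-2-methylnaphthalen-1-yl)-6,8-dimethoxy-3-methyl-1-oxo-3,4-dihydroisoquinoline-2(1H)-carboxylate
Conditions: Boc2O, DMAP (0.2 equiv), MeCN, rt
Reagents that add atoms: di-tert-butyl dicarbonate CC(C)(C)OC(=O)OC(=O)OC(C)(C)C
Why: DMAP-catalysed N-acylation of the lactam gives an imide-like N-Boc lactam whose ring carbonyl is activated towards nucleophiles, with C3 untouched.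

**Step 11**
Reactants: 18 tert-butyl (3S)-5-(4,5-dimethoxy-2-methylnaphthalen-1-yl)-6,8-dimethoxy-3-methyl-1-oxo-3,4-dihydroisoquinoline-2(1H)-carboxylate
Product: 19 tert-butyl N-[(2S)-1-[2-acetyl-6-(4,5-dimethoxy-2-methylnaphthalen-1-yl)-3,5-dimethoxyphenyl]propan-2-yl]carbamate
Conditions: MeLi (1.2 equiv), THF, −78 °C; then aq. NH4Cl
Reagents that add atoms: methyllithium [Li]C
Why: Organolithium ring opening of an N-acyl lactam: methyllithium adds to the ring carbonyl, the ring opens to the aryl methyl ketone with nitrogen leaving as its Boc carbamate anion, and this anion together with the two ortho substituents of the new ketone should hold back a second addition; C3 is not involved.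

**Step 12**
Reactants: 19 tert-butyl N-[(2S)-1-[2-acetyl-6-(4,5-dimethoxy-2-methylnaphthalen-1-yl)-3,5-dimethoxyphenyl]propan-2-yl]carbamate
Product: 21 O-methylancistrocladinine, via amino ketone 20 (not isolated)
Conditions: TFA, CH2Cl2, 0 °C to rt; then aq. NaHCO3, rt
Reagents that add atoms: none
Why: Acidolysis of the Boc group and, on neutralisation, intramolecular condensation of the primary amine with the ortho acetyl group give the six-membered cyclic imine; no bond to C3 is broken, so 3S is retained.

**Compound list**

1 | 2-bromoanisole | COc1ccccc1Br | starting material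
2 | 2-methoxyphenyllithium | [Li]c1ccccc1OC | intermediate
3 | lithium pentacarbonyl[(2-methoxyphenyl)(oxido)methylidene]chromate (lithium acylchromate) | [Li+].[O-]C(c1ccccc1OC)=[Cr](=C=O)(=C=O)(=C=O)(=C=O)=C=O | intermediate
4 | pentacarbonyl[methoxy(2-methoxyphenyl)methylidene]chromium | COC(c1ccccc1OC)=[Cr](=C=O)(=C=O)(=C=O)(=C=O)=C=O | intermediate
5 | propyne | CC#C | starting material
6 | tricarbonyl(η6-4,5-dimethoxy-2-methylnaphthalen-1-ol)chromium | COc1cc(C)c(O)c2cccc(OC)c12.O=C=[Cr](=C=O)=C=O | intermediate
7 | 4,5-dimethoxy-2-methylnaphthalen-1-ol | COc1cc(C)c(O)c2cccc(OC)c12 | intermediate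
8 | 4,5-dimethoxy-2-methylnaphthalen-1-yl trifluoromethanesulfonate | COc1cc(C)c(OS(=O)(=O)C(F)(F)F)c2cccc(OC)c12 | intermediate
9 | methyl 2,4-dimethoxybenzoate | COC(=O)c1ccc(OC)cc1OC | starting material
10 | methyl 5-bromo-2,4-dimethoxybenzoate | COC(=O)c1cc(Br)c(OC)cc1OC | intermediate
11 | methyl 2,4-dimethoxy-5-(4,4,5,5-tetramethyl-1,3,2-dioxaborolan-2-yl)benzoate | COC(=O)c1cc(B2OC(C)(C)C(C)(C)O2)c(OC)cc1OC | intermediate
12 | methyl 5-(4,5-dimethoxy-2-methylnaphthalen-1-yl)-2,4-dimethoxybenzoate | COC(=O)c1cc(-c2c(C)cc(OC)c3c(OC)cccc23)c(OC)cc1OC | intermediate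
13 | 5-(4,5-dimethoxy-2-methylnaphthalen-1-yl)-2,4-dimethoxybenzoic acid | OC(=O)c1cc(-c2c(C)cc(OC)c3c(OC)cccc23)c(OC)cc1OC | intermediate
14 | 5-(4,5-dimethoxy-2-methylnaphthalen-1-yl)-2,4-dimethoxybenzoyl chloride | ClC(=O)c1cc(-c2c(C)cc(OC)c3c(OC)cccc23)c(OC)cc1OC | intermediate
15 | 5-(4,5-dimethoxy-2-methylnaphthalen-1-yl)-2,4-dimethoxy-N-(pivaloyloxy)benzamide | COc1cc(OC)c(-c2c(C)cc(OC)c3c(OC)cccc23)cc1C(=O)NOC(=O)C(C)(C)C | intermediate
16 | propene | CC=C | starting material
17 | (3S)-5-(4,5-dimethoxy-2-methylnaphthalen-1-yl)-6,8-dimethoxy-3-methyl-3,4-dihydroisoquinolin-1(2H)-one | COc1cc(OC)c(-c2c(C)cc(OC)c3c(OC)cccc23)c2c1C(=O)N[C@@H](C)C2 | intermediate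
18 | tert-butyl (3S)-5-(4,5-dimethoxy-2-methylnaphthalen-1-yl)-6,8-dimethoxy-3-methyl-1-oxo-3,4-dihydroisoquinoline-2(1H)-carboxylate | COc1cc(OC)c(-c2c(C)cc(OC)c3c(OC)cccc23)c2c1C(=O)N(C(=O)OC(C)(C)C)[C@@H](C)C2 | intermediate
19 | tert-butyl N-[(2S)-1-[2-acetyl-6-(4,5-dimethoxy-2-methylnaphthalen-1-yl)-3,5-dimethoxyphenyl]propan-2-yl]carbamate | COc1cc(OC)c(-c2c(C)cc(OC)c3c(OC)cccc23)c(C[C@H](C)NC(=O)OC(C)(C)C)c1C(C)=O | intermediate
20 | 1-[2-[(2S)-2-aminopropyl]-3-(4,5-dimethoxy-2-methylnaphthalen-1-yl)-4,6-dimethoxyphenyl]ethan-1-one | COc1cc(OC)c(-c2c(C)cc(OC)c3c(OC)cccc23)c(C[C@H](C)N)c1C(C)=O | intermediate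
21 | O-methylancistrocladinine, (3S)-5-(4,5-dimethoxy-2-methylnaphthalen-1-yl)-6,8-dimethoxy-1,3-dimethyl-3,4-dihydroisoquinoline | COc1cc(OC)c(-c2c(C)cc(OC)c3c(OC)cccc23)c2c1C(C)=N[C@@H](C)C2 | target

**Step count**

Total: 12 steps. Longest linear sequence: 10 steps (steps 1, 2, 3, 6, 7, 8, 9, 10, 11, 12, from 2-bromoanisole).

**Steps most likely to fail**

Step 9. Metalation of the single available C–H bond may be slowed so much by the orthogonal naphthyl ring beside it that solvolysis or Lossen-type breakdown of the N–O function overtakes annulation. Propene, which has no electronic bias, may also insert partly in the opposite sense or with incomplete facial control. The fallback inverts the order of annulation and biaryl coupling; it sets out from 10 (with 8 for the naphthalene) and returns at 17. Ester 10 would be saponified (LiOH) to 5-bromo-2,4-dimethoxybenzoic acid F1, converted with oxalyl chloride into 5-bromo-2,4-dimethoxybenzoyl chloride F2, and acylated onto O-pivaloylhydroxylamine to give 5-bromo-2,4-dimethoxy-N-(pivaloyloxy)benzamide F3. The same rhodium-catalysed annulation with propene, now at a C–H bond flanked only by bromine, should give (3S)-5-bromo-6,8-dimethoxy-3-methyl-3,4-dihydroisoquinolin-1(2H)-one F4. On this small lactam, regio- and enantiomeric purity can be checked and raised by crystallisation before the naphthalene is committed. Triflate 8 would be borylated (B2pin2, Pd(OAc)2/SPhos, KOAc) to 2-(4,5-dimethoxy-2-methylnaphthalen-1-yl)-4,4,5,5-tetramethyl-1,3,2-dioxaborolane F5. A Suzuki–Miyaura coupling of F4 with F5 (Pd(OAc)2/SPhos, K3PO4, toluene/H2O, 110 °C) would then build the tetra-ortho-substituted axis and give 17.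

Step 11. Methyllithium may attack the Boc carbonyl (returning 17) or fail to add to the electron-rich ring carbonyl, which is flanked by the C8 methoxy group. The fallback replaces carbonyl addition by cross-coupling at the imidoyl oxidation level; it sets out from 17 and returns at 21, bypassing 18 to 20. Lactam 17 would be heated with POCl3 to give (3S)-1-chloro-5-(4,5-dimethoxy-2-methylnaphthalen-1-yl)-6,8-dimethoxy-3-methyl-3,4-dihydroisoquinoline F6. This imidoyl chloride would be methylated by iron-catalysed Kumada-type coupling (MeMgBr, Fe(acac)3 cat., THF/NMP, 0 °C) to give 21 directly.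

Step 2. The very electron-rich naphthol may be oxidised by air to the naphthoquinone while the chromium is being removed, and the volatile alkyne may be lost before insertion. The fallback removes the free naphthol from the isolation sequence; it sets out from 4 (with 5) and returns at 8. The benzannulation would be run in the presence of Ac2O and Et3N, so that the phenol is acetylated in the flask and isolated as air-stable 4,5-dimethoxy-2-methylnaphthalen-1-yl acetate F7. The acetate would then be cleaved under argon (K2CO3, degassed MeOH) to 7, which is triflated in the same flask with PhNTf2 to give 8.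

**Further compounds**

F1 | step 9 | 5-bromo-2,4-dimethoxybenzoic acid | OC(=O)c1cc(Br)c(OC)cc1OC
F2 | step 9 | 5-bromo-2,4-dimethoxybenzoyl chloride | ClC(=O)c1cc(Br)c(OC)cc1OC
F3 | step 9 | 5-bromo-2,4-dimethoxy-N-(pivaloyloxy)benzamide | COc1cc(OC)c(Br)cc1C(=O)NOC(=O)C(C)(C)C
F4 | step 9 | (3S)-5-bromo-6,8-dimethoxy-3-methyl-3,4-dihydroisoquinolin-1(2H)-one | COc1cc(OC)c(Br)c2c1C(=O)N[C@@H](C)C2
F5 | step 9 | 2-(4,5-dimethoxy-2-methylnaphthalen-1-yl)-4,4,5,5-tetramethyl-1,3,2-dioxaborolane | COc1cc(C)c(B2OC(C)(C)C(C)(C)O2)c2cccc(OC)c12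
F6 | step 11 | (3S)-1-chloro-5-(4,5-dimethoxy-2-methylnaphthalen-1-yl)-6,8-dimethoxy-3-methyl-3,4-dihydroisoquinoline | COc1cc(OC)c(-c2c(C)cc(OC)c3c(OC)cccc23)c2c1C(Cl)=N[C@@H](C)C2
F7 | step 2 | 4,5-dimethoxy-2-methylnaphthalen-1-yl acetate | COc1cc(C)c(OC(C)=O)c2cccc(OC)c12
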